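## Structural features

The target is cryptostictic acid drawn as its (R)-lactol, a tetracyclic depsidone. Two benzene rings, A and B, are joined twice, by a diaryl ether oxygen and by an ester, so that a seven-membered dioxepinone (ring C) lies between them; ring B also carries a fused five-membered hydroxy-lactone (ring D, a 3-hydroxyphthalide). Ring A is pentasubstituted (methoxy, a hydroxymethyl group between the methoxy carbon and the ether carbon, the ether oxygen, the ring C carbonyl, a C-methyl). Ring B is hexasubstituted: going round, the ether carbon, the lactol-bearing carbon, the lactone-carbonyl-bearing carbon, a phenol carbon, the C-methyl carbon and the ester-oxygen carbon. The only stereocentre is the lactol carbon of ring D; it has no stereogenic neighbour and, as a hemiacetal, can epimerise by opening to the 2-formylbenzoic acid. The fragile groups are the aryl ester of ring C (cleaved by hydroxide, alkoxide and amines), the lactol, and the benzylic alcohol of ring A, which sits between two oxygen-bearing carbons and ionises easily in acid. The real difficulty is threefold: the fully substituted ring B, an ether between two carbons that each have two ortho substituents, and a labile stereocentre that must be delivered as one enantiomer. The key step uses the oxygen pattern of ring B: the phenol carbon and the ester-oxygen carbon flank the C-methyl carbon as in a resorcinol, and the ester-oxygen carbon is bonded to the ether carbon. Ring B is therefore the dehydrogenated form of a 2-methylcyclohexane-1,3-dione with the aryloxy group on C4, and its ether carbon and ester-oxygen carbon correspond to the α-carbon and carbonyl carbon of an aryloxyacetic ester of ring A.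

## Logic of the disconnections

20 to 19. The free lactol of 20 is the only species in the plan whose stereocentre can invert, so the last cut is the acyl C–O bond of a lactol ester. Nothing in the skeleton is simplified; the gain is a configurationally locked precursor. The forward step must break the bond on the acyl side only, under neutral conditions, so that no bond to the stereocentre is touched and ring C survives.

19 to 18. The O–H bond of the primary alcohol is exchanged for an O–Si bond. The silyl ether is needed because the benzylic alcohol would compete in acylations and ionise in acid. The forward step must remove silicon without base, which would cleave the activated lactol ester.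

18 to 17. The acyl–oxygen bond at the lactol is cut and the stereocentre is released, which leads to racemic 17. From here backwards no stereochemistry has to be carried. The forward step must acylate one lactol enantiomer faster than the other while the two interconvert, which calls for a chiral acyl-transfer catalyst and a base that opens and recloses the lactol.

17 to 16. The lactol O–H is traced to an O–CH3 bond. The methyl acetal keeps the lactol, and the open formyl acid behind it, out of the ring C closure. The price is a hydrolysis that must be acidic (base would open ring C) and mild enough for the silyl ether.

16 to 15. Ring C is opened at its ester C–O bond, which leaves a hydroxy acid in which the ether already holds the acid of ring A beside the phenol of ring B. Two arenes joined by one atom are far simpler than the bridged system. The forward step must activate a di-ortho-substituted acid, and the second phenol must stay out, which its position and its hydrogen bond to ring D ensure.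

15 to 14. Three bonds are restored: the two acid O–H bonds become O–C bonds to tert-butyl groups, and the lactone C–O bond of ring D is cut to an ester beside a dimethyl acetal. One acid treatment should do all three in the forward direction. It must leave the silyl ether intact and must not tert-butylate the arenes.

14 to 13. Ring B is dearomatised: two hydrogens are added (at the acetal-bearing and the aryloxy-bearing carbon) and both phenols become ketones. This exposes the cyclohexane-1,3-dione that an anionic annulation delivers. The forward dehydrogenation must be non-acidic, because acid would expel methanol from the acetal, and it must spare the benzylic silyl ether.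

13 to 8 and 11. Two C–C bonds are cut: the bond between the aryloxy-bearing carbon and the acetal-bearing carbon, and the bond between the methyl-bearing carbon and the neighbouring carbonyl carbon. This splits the hexasubstituted ring into an aryloxyacetate and an alkylidene ketoester. The ether oxygen is already attached, so the hindered diaryl ether never has to be made by coupling. The forward step needs conjugate addition before acyl substitution, and an enolate that does not attack the ring A ester.

11 to 9 and 10. The C=C bond is cut by a retro-condensation to an active methylene compound and an aldehyde that carries the future lactol carbon as its acetal. The forward condensation must not touch the acetal or the tert-butyl ester.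

8 to 6 and 7. The O–CH2 bond of the aryloxyacetate is cut to a phenol and an α-bromo ester. The forward alkylation must come after the formyl group has been reduced and protected, because an ortho aldehyde would condense with the new acetate.

6 to 5 to 4 to 3. The O–Si bond, then a C–H bond of the hydroxymethyl group (reduction of an aldehyde), then the aryl–CHO bond are cut. The forward formylation must go ortho to the phenol only and must tolerate a tert-butyl ester, which excludes Lewis-acid methods.

3 to 2 to 1. The O–CH3 bond of the para oxygen and the ester O–C(tert-butyl) bond are cut, which reaches the commercial acid 1. Starting from the acid avoids saponifying a hindered methyl ester. The forward esterification must be alkylative, since the acyl carbon is blocked on both sides.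

## Other disconnections considered

Alternative 1: The cut removes the diaryl ether C–O bond at ring A and the C–C bond between ring A and its hydroxymethyl carbon, which is traced to CO2.
- Forward key step: the depside A2 has an ortho-silylaryl triflate on ring A, esterified to a silyl-capped ring B phenol. CsF under CO2 frees the phenoxide and generates the ring A aryne. The phenoxide adds to the aryne carbon beside the ester-bearing carbon, which closes ring C, and the resulting aryl anion is carboxylated to A1. Reduction of the new acid, debenzylation and release of the lactol would follow.
- In its favour: the hindered ether forms intramolecularly under mild conditions; the methoxy group and the tether both steer the oxygen to the correct aryne carbon; the depside ester is made early by simple acylation; one operation closes ring C and adds a ring A carbon.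
- Against it here: A2 already contains the complete hexasubstituted ring B with ring D, so the hardest part has to come from a separate arene synthesis. The freed phenoxide sits ortho to the acylated oxygen, and acyl migration between the two neighbouring oxygens would scramble ether and ester positions. Carboxylation must outrun protonation. The new acid must be reduced in the presence of ring C and the ring D acylal.
- Comparison: on ether formation it is the equal of the chosen plan, since both avoid an intermolecular hindered coupling. On closing ring C without a separate lactonisation it is the better. On building ring B the chosen plan is stronger, because it assembles all six substituted carbons from two acyclic pieces. The step count is expected to be higher once both halves of A2 are made, and the same final resolution of the lactol is needed.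

Alternative 2: Rings B and D are cut together to the triyne A4 (a 1,3-diyne tethered through an acetal-ester to a silylalkyne), and the depside C–O bond is cut to the ring A salicylic acid A5.
- Forward key step: heating A4 with A5 triggers the hexadehydro-Diels–Alder cyclisation. It forms one bond from the methyl-bearing carbon to the silyl-bearing carbon and one between the two ring-fusion carbons. The acid then adds across the aryne to give depside A3.
- In its favour: two rings, two C–C bonds and one C–O bond form in a thermal step without reagents or strong base; the tether fixes the position of every ring B carbon substituent; both partners are simple. On bond-forming efficiency in the key step it is the better plan.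
- Against it here: A3 still lacks the two oxygens that matter most. The ether position is a C–H and the phenol position a C–Si, so a Fleming–Tamao oxidation, halogenation of the last ring position and a copper-mediated Ullmann closure must follow. That late hindered etherification is what the chosen plan avoids. The acid must add with its oxygen on the aryne carbon remote from the ring fusion, which is expected but not assured. The free phenol of A5 can compete in the trapping, and the acylal tether of A4 is delicate.
- Comparison: equal in convergence and in the end-game at the lactol; better in the complexity gained in one step; weaker in what remains afterwards, so no saving in steps is expected.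

Alternative 3: Both C–O bonds of the ring D oxygen are removed, leading to the benzocyclobutenone A7 with the silyloxy group on its sp3 carbon.
- Forward key step: a peracid adds to the strained ketone and the oxygenated carbon migrates with retention (Baeyer–Villiger), giving A6, the bis-silyl ether of the target.
- In its favour: the stereocentre is carried as a carbon centre that cannot enolise without forming an antiaromatic four-membered ring. It is transferred with retention, and the lactol emerges silylated and therefore locked. On the stereochemical problem this is the better solution, since a stereospecific step replaces a dynamic resolution. Only one deprotection follows.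
- Against it here: it is an end-game tactic. A7 contains both arenes, the ether and ring C, plus a strained ring on the hexasubstituted ring B, and none of that construction is addressed. An enantioselective route to the oxygenated four-membered ketone is required. The electron-rich aryl group with its ortho phenol is a competing migrating group, and the peracid can oxidise the phenol. The final fluoride treatment of a lactol silyl ether risks racemisation and ring C cleavage.
- Comparison: shorter and stereochemically cleaner after the key step; before it, it needs everything the chosen plan delivers and more. It is complementary to the chosen plan and could serve as its end-game, but does not replace it.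

Key step: step 8

Assumption: the lactol carbon of a 3-hydroxyphthalide epimerises through its ring-opened formyl acid, so the (R)-enantiomer is treated as a kinetically isolated form that is released last under neutral conditions and handled cold; the enantiomer of the acyl-transfer catalyst in step 13 is taken to be the one that leads to the (R)-ester.

Step 1
Reactants: 1 orsellinic acid (2,4-dihydroxy-6-methylbenzoic acid)
Product: 2 tert-butyl 2,4-dihydroxy-6-methylbenzoate
Conditions: O-tert-butyl-N,N'-diisopropylisourea (2.5 equiv), THF/CH2Cl2, rt
Reagents that add atoms: O-tert-butyl-N,N'-diisopropylisourea, CC(C)NC(=NC(C)C)OC(C)(C)C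
Why: Alkylative esterification: the acid protonates the isourea and the carboxylate takes the tert-butyl group at oxygen, so the hindered acyl carbon is never attacked; the less acidic phenols do not react without a catalyst, and the low temperature avoids decarboxylation.

Step 2
Reactants: 2 tert-butyl 2,4-dihydroxy-6-methylbenzoate
Product: 3 tert-butyl 2-hydroxy-4-methoxy-6-methylbenzoate
Conditions: MeI (1.1 equiv), K2CO3 (1.1 equiv), acetone, rt to 40 °C
Reagents that add atoms: iodomethane, CI
Why: Williamson etherification; the hydroxyl para to the ester is the more acidic and accessible one, while the ortho hydroxyl is held in a hydrogen bond to the ester carbonyl, the usual selectivity of orsellinates.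

Step 3
Reactants: 3 tert-butyl 2-hydroxy-4-methoxy-6-methylbenzoate
Product: 4 tert-butyl 3-formyl-2-hydroxy-4-methoxy-6-methylbenzoate
Conditions: MgCl2 (2 equiv), Et3N (4 equiv), (CH2O)n (6 equiv), MeCN, reflux
Reagents that add atoms: paraformaldehyde (as formaldehyde), C=O
Why: Magnesium-mediated ortho-formylation (Casnati–Skattebøl reaction): the magnesium phenoxide delivers formaldehyde to its ortho carbon and a second formaldehyde accepts hydride; C3 is the only free ortho position and is activated by the neighbouring methoxy group, and the basic medium spares the tert-butyl ester, which Lewis-acid formylations would not.

Step 4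
Reactants: 4 tert-butyl 3-formyl-2-hydroxy-4-methoxy-6-methylbenzoate
Product: 5 tert-butyl 2-hydroxy-3-(hydroxymethyl)-4-methoxy-6-methylbenzoate
Conditions: NaBH4, THF/MeOH, 0 °C
Reagents that add atoms: none
Why: Borohydride reduction of the aldehyde; the hindered tert-butyl ester is inert, and a cold neutral work-up avoids quinone-methide chemistry of the ortho-hydroxybenzyl alcohol.

Step 5
Reactants: 5 tert-butyl 2-hydroxy-3-(hydroxymethyl)-4-methoxy-6-methylbenzoate
Product: 6 tert-butyl 3-({[tert-butyl(diphenyl)silyl]oxy}methyl)-2-hydroxy-4-methoxy-6-methylbenzoate
Conditions: TBDPSCl (1.05 equiv), imidazole, CH2Cl2, 0 °C to rt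
Reagents that add atoms: tert-butyl(chloro)diphenylsilane, CC(C)(C)[Si](Cl)(c1ccccc1)c1ccccc1
Why: Silylation of the primary alcohol; the phenol is flanked on both sides and hydrogen-bonded to the ester, so the bulky silyl chloride takes the primary hydroxyl only, and this silyl group is chosen because it must later survive trifluoroacetic acid.

Step 6
Reactants: 6 tert-butyl 3-({[tert-butyl(diphenyl)silyl]oxy}methyl)-2-hydroxy-4-methoxy-6-methylbenzoate; 7 methyl bromoacetate
Product: 8 tert-butyl 3-({[tert-butyl(diphenyl)silyl]oxy}methyl)-4-methoxy-2-(2-methoxy-2-oxoethoxy)-6-methylbenzoate (ring A aryloxyacetate)
Conditions: Cs2CO3, DMF, rt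
Reagents that add atoms: none
Why: Williamson O-alkylation of the caesium phenoxide with a reactive α-bromo ester; carbonate cannot enolise the product, so no Dieckmann chemistry starts, and the step is placed after reduction and silylation because an ortho-formyl group would condense with the new acetate to a benzofuran.

Step 7
Reactants: 9 tert-butyl 3-oxopentanoate; 10 2,2-dimethoxyacetaldehyde
Product: 11 tert-butyl 2-(2,2-dimethoxyethylidene)-3-oxopentanoate (E/Z mixture)
Conditions: piperidine (10 mol %), AcOH (10 mol %), 4 Å molecular sieves, CH2Cl2, 0 °C to rt
Reagents that add atoms: none
Why: Knoevenagel condensation at the methylene between ketone and ester, with the aldehyde dried from its commercial aqueous solution; the mild amine/acid pair leaves the acetal and the tert-butyl ester intact, and the alkene geometry is irrelevant because the double bond is consumed in step 8.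

Step 8
Reactants: 8 ring A aryloxyacetate; 11 tert-butyl 2-(2,2-dimethoxyethylidene)-3-oxopentanoate
Product: 13 aryloxy cyclohexane-1,3-dione (tert-butyl ester; diastereomer mixture), via Michael adduct 12 (not isolated)
Conditions: LiN(iPr)2 (1.1 equiv), THF, −78 °C; 11, −78 °C; LiN(iPr)2 (1.2 equiv), −78 to 0 °C; AcOH, −78 °C
Reagents that add atoms: none
Why: LiN(iPr)2 converts 8 into its lithium enolate, which adds in conjugate fashion to the doubly activated alkene of 11 and so joins the future ether carbon to the acetal-bearing carbon, the adduct resting as the chelated lithium enolate of ketoester 12. The second charge of base removes a proton from the CH2 of the propanoyl group, and the dianion attacks the methyl ester through this γ-carbon, joining the methyl-bearing carbon to the future ester-oxygen carbon with loss of methoxide. The closest known chemistry is the Michael–Claisen (Michael–Dieckmann) annulation of ester and malonate enolates with enones and alkylidene 1,3-dicarbonyl compounds to cyclohexane-1,3-diones, together with the γ-acylation of ketoester dianions. Ring B closes by a 6-exo-trig acyl substitution. The four sp3 centres that form are not controlled and need not be, since each is flattened in step 9, so the diastereomer and enol mixture is carried on as such. Conjugate addition has to outrun proton transfer and self-condensation, which the very electrophilic acceptor at −78 °C secures, and the enolate has to leave the ring A ester alone, which the tert-butyl group and the two ortho substituents secure by blocking the five-membered Dieckmann closure to a benzofuranone; the tert-butyl ester of 11 likewise excludes acyl substitution there. The closure is regiochemically unambiguous because only the γ-carbanion reaches the methyl ester through a six-membered transition state, and the methoxide set free deprotonates the product dione, which makes the sequence irreversible. The cold acetic acid quench avoids acid-induced loss of methanol from the acetal.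

Step 9
Reactants: 13 aryloxy cyclohexane-1,3-dione
Product: 14 tert-butyl 2-(dimethoxymethyl)-4,6-dihydroxy-5-methyl-3-(ring A aryloxy)benzoate
Conditions: DDQ (1.1 equiv), 1,4-dioxane, rt to 50 °C
Reagents that add atoms: none
Why: Quinone dehydrogenation of a cyclohexane-1,3-dione: DDQ abstracts hydride from the ring C–H next to the enolised ketoester, loss of a proton gives the enedione and this tautomerises to the resorcinol; the medium stays near neutral, which the acetal, both tert-butyl esters and the silyl ether tolerate.

Step 10
Reactants: 14 tert-butyl 2-(dimethoxymethyl)-4,6-dihydroxy-5-methyl-3-(ring A aryloxy)benzoate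
Product: 15 ring A benzoic acid bearing the 3-methoxyphthalide of ring B (racemic)
Conditions: TFA/CH2Cl2 (1:4), anhydrous, 0 °C to rt
Reagents that add atoms: none
Why: Acidolysis of both tert-butyl esters by alkyl–oxygen cleavage; the acetal ionises and the neighbouring carboxyl group closes ring D on the oxocarbenium ion, so that without water the lactol is obtained as its methyl acetal, which masks it for step 11; ring B has no free position for tert-butylation and the silyl ether withstands the acid.

Step 11
Reactants: 15 ring A benzoic acid bearing the 3-methoxyphthalide of ring B
Product: 16 silyl-protected depsidone with ring D as methyl acetal (racemic)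
Conditions: EDC·HCl (1.5 equiv), 4-(dimethylamino)pyridine (0.2 equiv), CH2Cl2 (2 mM), 0 °C to rt
Reagents that add atoms: none
Why: Carbodiimide lactonisation, the classical closure of depsidones: the O-acylisourea of the ring A acid is attacked by the ring B phenol that the ether bridge holds beside it (7-exo-trig), while the other phenol cannot reach and is hydrogen-bonded to the ring D carbonyl; high dilution suppresses dimerisation and the medium is not basic enough for a Smiles rearrangement of the ether.

Step 12
Reactants: 16 silyl-protected depsidone with ring D as methyl acetal
Product: 17 silyl-protected racemic lactol (O-silyl cryptostictic acid)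
Conditions: 1 M aq. HCl/THF (1:3), 45 °C
Reagents that add atoms: water, O
Why: Acid-catalysed hydrolysis of the cyclic acylal (pseudo-ester), which is far more labile than an ordinary ester or the silyl ether; the aryl ester of ring C is stable to dilute acid, and the lactol forms as the racemate.

Step 13
Reactants: 17 silyl-protected racemic lactol
Product: 18 silyl-protected (R)-lactol propanoate
Conditions: (EtCO)2O (1.5 equiv), iPr2NEt (1.5 equiv), HyperBTM [cis-3-isopropyl-2-phenyl-3,4-dihydro-2H-benzo[4,5]thiazolo[3,2-a]pyrimidine, 5 mol %, one enantiomer], CHCl3, 0 °C
Reagents that add atoms: propanoic anhydride, CCC(=O)OC(=O)CC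
Why: Acylative dynamic kinetic resolution of a 3-hydroxyphthalide by a chiral Lewis-base acyl-transfer catalyst: the amine base interconverts the lactol enantiomers through the ring-opened formyl carboxylate while the chiral N-acyl isothiouronium ion propanoylates one of them faster, and acylation locks the centre; the (R) configuration is set by the catalyst, whose enantiomer is chosen accordingly, and the only other hydroxyl, the phenol, is deactivated by its hydrogen bond to the lactone carbonyl.

Step 14
Reactants: 18 silyl-protected (R)-lactol propanoate
Product: 19 (R)-lactol propanoate of cryptostictic acid
Conditions: HF·pyridine, pyridine, THF, 0 °C to rt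
Reagents that add atoms: none
Why: Fluoride-driven cleavage of the silyl ether under weakly acidic, water-free conditions; no bond to the stereocentre is involved, and the acylal and the ring C ester, which basic fluoride would attack, are left alone.

Step 15
Reactants: 19 (R)-lactol propanoate of cryptostictic acid
Product: 20 (R)-cryptostictic acid (target)
Conditions: Candida antarctica lipase B (immobilised), n-BuOH (5 equiv), MTBE, 20 °C; filter, evaporate cold
Reagents that add atoms: none
Why: Lipase-catalysed alcoholysis of the activated lactol ester: the serine of the enzyme attacks the propanoyl carbonyl and the acyl–oxygen bond breaks, so the configuration at the lactol carbon is retained; the medium is neutral and free of water and base, the conditions under which the released (R)-lactol epimerises most slowly.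

Compound list (ArA = 2-(tert-butoxycarbonyl)-6-({[tert-butyl(diphenyl)silyl]oxy}methyl)-5-methoxy-3-methylphenyl, the ring A aryl group of 8)

1 | orsellinic acid (2,4-dihydroxy-6-methylbenzoic acid) | Cc1cc(O)cc(O)c1C(=O)O | starting material
2 | tert-butyl 2,4-dihydroxy-6-methylbenzoate | Cc1cc(O)cc(O)c1C(=O)OC(C)(C)C | intermediate
3 | tert-butyl 2-hydroxy-4-methoxy-6-methylbenzoate | COc1cc(C)c(C(=O)OC(C)(C)C)c(O)c1 | intermediate
4 | tert-butyl 3-formyl-2-hydroxy-4-methoxy-6-methylbenzoate | COc1cc(C)c(C(=O)OC(C)(C)C)c(O)c1C=O | intermediate
5 | tert-butyl 2-hydroxy-3-(hydroxymethyl)-4-methoxy-6-methylbenzoate | COc1cc(C)c(C(=O)OC(C)(C)C)c(O)c1CO | intermediate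
6 | tert-butyl 3-({[tert-butyl(diphenyl)silyl]oxy}methyl)-2-hydroxy-4-methoxy-6-methylbenzoate | COc1cc(C)c(C(=O)OC(C)(C)C)c(O)c1CO[Si](c1ccccc1)(c1ccccc1)C(C)(C)C | intermediate
7 | methyl bromoacetate | COC(=O)CBr | starting material
8 | tert-butyl 3-({[tert-butyl(diphenyl)silyl]oxy}methyl)-4-methoxy-2-(2-methoxy-2-oxoethoxy)-6-methylbenzoate (ring A aryloxyacetate) | COC(=O)COc1c(C(=O)OC(C)(C)C)c(C)cc(OC)c1CO[Si](c1ccccc1)(c1ccccc1)C(C)(C)C | intermediate
9 | tert-butyl 3-oxopentanoate | CCC(=O)CC(=O)OC(C)(C)C | starting material
10 | 2,2-dimethoxyacetaldehyde | COC(OC)C=O | starting material
11 | tert-butyl 2-(2,2-dimethoxyethylidene)-3-oxopentanoate (E/Z mixture) | CCC(=O)C(C(=O)OC(C)(C)C)=CC(OC)OC | intermediate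
12 | 1-tert-butyl 5-methyl 3-(dimethoxymethyl)-4-(ArA-oxy)-2-propanoylpentanedioate (Michael adduct, diastereomer mixture, lithium enolate in the flask) | CCC(=O)C(C(=O)OC(C)(C)C)C(C(OC)OC)C(Oc1c(C(=O)OC(C)(C)C)c(C)cc(OC)c1CO[Si](c1ccccc1)(c1ccccc1)C(C)(C)C)C(=O)OC | intermediate
13 | tert-butyl 2-(dimethoxymethyl)-5-methyl-4,6-dioxo-3-(ArA-oxy)cyclohexane-1-carboxylate (diastereomer and enol mixture) | CC(C)(C)OC(=O)C1C(C(OC)OC)C(Oc2c(C(=O)OC(C)(C)C)c(C)cc(OC)c2CO[Si](c2ccccc2)(c2ccccc2)C(C)(C)C)C(=O)C(C)C1=O | intermediate
14 | tert-butyl 2-(dimethoxymethyl)-4,6-dihydroxy-5-methyl-3-(ArA-oxy)benzoate | CC(C)(C)OC(=O)c1c(C(OC)OC)c(Oc2c(C(=O)OC(C)(C)C)c(C)cc(OC)c2CO[Si](c2ccccc2)(c2ccccc2)C(C)(C)C)c(O)c(C)c1O | intermediate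
15 | 3-({[tert-butyl(diphenyl)silyl]oxy}methyl)-2-[(5,7-dihydroxy-3-methoxy-6-methyl-1-oxo-1,3-dihydro-2-benzofuran-4-yl)oxy]-4-methoxy-6-methylbenzoic acid (racemic at the acetal carbon) | COc1cc(C)c(C(=O)O)c(Oc2c(O)c(C)c(O)c3c2C(OC)OC3=O)c1CO[Si](c1ccccc1)(c1ccccc1)C(C)(C)C | intermediate
16 | depsidone from 15: ring C closed between the ring A acid and the ring B phenol next to the ether; ring D as 3-methoxyphthalide (racemic); ring A CH2O-silyl ether | COc1cc(C)c2c(c1CO[Si](c1ccccc1)(c1ccccc1)C(C)(C)C)Oc1c(c(C)c(O)c3c1C(OC)OC3=O)OC2=O | intermediate
17 | O-[tert-butyl(diphenyl)silyl] cryptostictic acid, racemic lactol | COc1cc(C)c2c(c1CO[Si](c1ccccc1)(c1ccccc1)C(C)(C)C)Oc1c(c(C)c(O)c3c1C(O)OC3=O)OC2=O | intermediate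
18 | O-[tert-butyl(diphenyl)silyl] cryptostictic acid (R)-lactol propanoate | COc1cc(C)c2c(c1CO[Si](c1ccccc1)(c1ccccc1)C(C)(C)C)Oc1c(c(C)c(O)c3c1[C@H](OC(=O)CC)OC3=O)OC2=O | intermediate
19 | cryptostictic acid (R)-lactol propanoate | COc1cc(C)c2c(c1CO)Oc1c(c(C)c(O)c3c1[C@H](OC(=O)CC)OC3=O)OC2=O | intermediate
20 | (R)-cryptostictic acid, CNP0367167.1 | COc1cc(C)c2c(c1CO)Oc1c(c(C)c(O)c3c1[C@H](O)OC3=O)OC2=O | target

Total step count: 15. Longest linear sequence: 14 steps (steps 1 to 6 and 8 to 15); step 7 is the one-step side branch.

Least certain steps

Step 8 (key step). The most likely failure is proton transfer in place of C–C bond formation: the enolate of 8 can deprotonate the acidic CH2 of 11, or the second charge of base can deprotonate the ester α-position of 12 instead of its propanoyl group. The sequence then stalls at the open chain or reverts by retro-Michael cleavage on warming. The fallback separates the two bond formations and removes the basic nucleophile. It sets out from 8, which is converted with LiN(iPr)2 and Me3SiCl into the silyl ketene acetal F1. F1 adds to 11 in a Mukaiyama–Michael reaction under Lewis-base catalysis (Bu4N[Ph3SiF2]), and 12 is isolated. 12 is then closed by a Dieckmann condensation under equilibrating conditions (KOtBu, THF/tBuOH), where the acidity of the product dione drives the closure. This returns to the route at 13.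

Step 3. The magnesium phenoxide of a salicylate is chelated by its own ester and is a weak nucleophile, so formylation may be slow and give way to condensation of the phenol with formaldehyde to diarylmethanes. The fallback sets out from 3 and uses a boron template instead of magnesium. Phenylboronic acid and paraformaldehyde with catalytic propanoic acid in hot toluene give the benzodioxaborin F2 by ortho-specific hydroxymethylation. Exchange with propane-1,3-diol frees the diol and returns to the route at 5, which also bypasses step 4.

Step 9. Oxidation may not stop at ring B: hydride abstraction at the benzylic silyl ether of the electron-rich ring A or further oxidation of the new resorcinol can compete. The hydroquinone formed is acidic enough to promote loss of methanol from the acetal, an internal redox aromatisation. The fallback sets out from 13 and activates the ring instead of using a stronger oxidant. LiN(SiMe3)2 and Me3SiCl give the bis(trimethylsilyl) dienol ether F3. Saegusa–Ito oxidation with Pd(OAc)2 (divalent palladium) in MeCN, followed by a desilylating work-up, returns to the route at 14.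

Step 12. Hydrolysis of the methyl acetal may be slow, and prolonged warming in aqueous acid invites loss of the silyl group followed by ionisation at the benzylic carbon. The fallback moves the hydrolysis to a stage where mild base can be used. It sets out from 15, in which ring C does not yet exist: aqueous NaHCO3 in THF followed by acidification gives the hydroxyphthalide acid F4. Ring C is then closed with trifluoroacetic anhydride through the mixed anhydride. This transiently caps the lactol as a trifluoroacetate that is lost on bicarbonate work-up, and the route is rejoined at 17.

Step 13. Poor discrimination between the lactol enantiomers is the main risk, because the reacting hydroxyl is crowded by the ether bridge and the silyloxymethyl group. Racemisation that is slow relative to acylation would turn the process into a simple kinetic resolution. The fallback replaces catalyst control by separation with recycling. It sets out from 17: non-selective propanoylation ((EtCO)2O, 4-(dimethylamino)pyridine) gives the racemic ester, and preparative chromatography on a chiral stationary phase separates 18 from its enantiomer, the (S)-propanoate F5. F5 is returned to 17 by lipase alcoholysis and resubmitted. The route is rejoined at 18.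

Step 15. The enzyme may not accept the bulky substrate, or the lactol may lose configuration by ring opening once released if the reaction is slow. The fallback changes the acyl group so that it can be removed chemically under near-neutral conditions. It sets out from 17: the resolution of step 13 is run with chloroacetic anhydride to give the silyl-protected chloroacetate F6, with the same spatial arrangement at the lactol carbon as in 18. HF·pyridine gives the chloroacetate F7, and thiourea with NaHCO3 in THF/EtOH removes the chloroacetyl group by S-alkylation and cyclisation. This returns to the route at 20.

Further compounds

F1 | step 8 | silyl ketene acetal of 8: 1-methoxy-1-(trimethylsilyloxy)-2-(ArA-oxy)ethene (E/Z mixture) | COC(O[Si](C)(C)C)=COc1c(C(=O)OC(C)(C)C)c(C)cc(OC)c1CO[Si](c1ccccc1)(c1ccccc1)C(C)(C)C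
F2 | step 3 | tert-butyl 7-methoxy-5-methyl-2-phenyl-4H-1,3,2-benzodioxaborinine-8... ring-fused boronate of 5 (phenol oxygen and benzylic oxygen bridged by B–Ph) | COc1cc(C)c(C(=O)OC(C)(C)C)c2OB(c3ccccc3)OCc12
F3 | step 9 | bis(trimethylsilyl) dienol ether of 13: tert-butyl 6-(dimethoxymethyl)-3-methyl-2,4-bis(trimethylsilyloxy)-5-(ArA-oxy)cyclohexa-1,3-diene-1-carboxylate | CC(C)(C)OC(=O)C1=C(O[Si](C)(C)C)C(C)=C(O[Si](C)(C)C)C(Oc2c(C(=O)OC(C)(C)C)c(C)cc(OC)c2CO[Si](c2ccccc2)(c2ccccc2)C(C)(C)C)C1C(OC)OC
F4 | step 12 | hydroxyphthalide acid: 15 with the lactol free in place of the methyl acetal (racemic) | COc1cc(C)c(C(=O)O)c(Oc2c(O)c(C)c(O)c3c2C(O)OC3=O)c1CO[Si](c1ccccc1)(c1ccccc1)C(C)(C)C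
F5 | step 13 | (S)-lactol propanoate, the enantiomer of 18 | COc1cc(C)c2c(c1CO[Si](c1ccccc1)(c1ccccc1)C(C)(C)C)Oc1c(c(C)c(O)c3c1[C@@H](OC(=O)CC)OC3=O)OC2=O
F6 | step 15 | silyl-protected lactol chloroacetate, same spatial arrangement at the lactol carbon as 18 (descriptor S, because the chloroacetoxy group outranks the ring oxygen) | COc1cc(C)c2c(c1CO[Si](c1ccccc1)(c1ccccc1)C(C)(C)C)Oc1c(c(C)c(O)c3c1[C@H](OC(=O)CCl)OC3=O)OC2=O
F7 | step 15 | lactol chloroacetate of cryptostictic acid, same spatial arrangement as 19 | COc1cc(C)c2c(c1CO)Oc1c(c(C)c(O)c3c1[C@H](OC(=O)CCl)OC3=O)OC2=O
A1 | alternative 1 | depsidone carboxylic acid (ring A CO2H in place of CH2OH, ring B phenol as benzyl ether, ring D as methyl acetal) | COc1cc(C)c2c(c1C(=O)O)Oc1c(c(C)c(OCc3ccccc3)c3c1C(OC)OC3=O)OC2=O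
A2 | alternative 1 | depside aryne precursor: ring A 2-(trifluoromethylsulfonyloxy)-3-(trimethylsilyl) benzoate esterified to the ring B phenol, whose neighbouring phenol is a tert-butyldimethylsilyl ether | COc1cc(C)c(C(=O)Oc2c(C)c(OCc3ccccc3)c3C(=O)OC(OC)c3c2O[Si](C)(C)C(C)(C)C)c(OS(=O)(=O)C(F)(F)F)c1[Si](C)(C)C
A3 | alternative 2 | depside with benzyldimethylsilyl group on ring B and ring D as ethyl acetal | COc1cc(C)c(C(=O)Oc2cc3C(OCC)OC(=O)c3c([Si](C)(C)Cc3ccccc3)c2C)c(O)c1CO[Si](C(C)C)(C(C)C)C(C)C
A4 | alternative 2 | 1-ethoxyhexa-2,4-diyn-1-yl 3-[benzyl(dimethyl)silyl]prop-2-ynoate (triyne) | CC#CC#CC(OCC)OC(=O)C#C[Si](C)(C)Cc1ccccc1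
A5 | alternative 2 | 2-hydroxy-4-methoxy-6-methyl-3-({[tri(propan-2-yl)silyl]oxy}methyl)benzoic acid | COc1cc(C)c(C(=O)O)c(O)c1CO[Si](C(C)C)(C(C)C)C(C)C
A6 | alternative 3 | bis(tert-butyldimethylsilyl) ether of the target (lactol and primary alcohol silylated) | COc1cc(C)c2c(c1CO[Si](C)(C)C(C)(C)C)Oc1c(c(C)c(O)c3c1[C@H](O[Si](C)(C)C(C)(C)C)OC3=O)OC2=O
A7 | alternative 3 | depsidone with a silyloxy benzocyclobutenone fused to ring B in place of ring D | COc1cc(C)c2c(c1CO[Si](C)(C)C(C)(C)C)Oc1c(c(C)c(O)c3c1[C@H](O[Si](C)(C)C(C)(C)C)C3=O)OC2=O
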